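**Retrosynthetic overview**
1. Target ⇐ ketal hydrolysis ⇐ Heck union of a core-bound (E)-iodoalkene with the terminal CH2 of an N-(cyclopentenolonyl)penta-2,4-dienamide; this closes the lower triene.
2. Key step: that dienamide ⇐ Beckmann-type 1,2-shift (the ring enol carbon migrates from carbon to nitrogen) of the oxime sulfonate of 2-pentadienoyl-cyclopentane-1,3-dione ⇐ C-acylation of cyclopentane-1,3-dione with penta-2,4-dienoic acid.
3. Iodoalkene ⇐ hydrostannation/iodination ⇐ ethynyl addition anti to the oxirane ⇐ asymmetric nucleophilic epoxidation of a quinone monoketal ⇐ oxidative dearomatisation of the anilide from 3-aminophenol and the upper trienoic acid.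
4. Upper acid ⇐ Heck coupling of (1E,3R)-1-iodo-3-methylpent-1-ene (Takai olefination of (R)-2-methylbutanal) with the same penta-2,4-dienoic acid.
5. Rings: the six-membered ring enters as benzene and is dearomatised first; the oxirane is closed second; the five-membered ring enters preformed and is joined last.

Assumption 1: (R)-2-methylbutan-1-ol is bought as the single enantiomer.
Assumption 2: the cinchonine-derived phase-transfer salt gives the (1S,6R)-epoxide drawn for 11; if the sense is the opposite one, the pseudo-enantiomeric cinchonidine-derived salt is used.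

**Route**

Step 1
Reactants: 1 (R)-2-methylbutan-1-ol
Product: 2 (R)-2-methylbutanal
Conditions: TEMPO (2,2,6,6-tetramethylpiperidin-1-oxyl, 10 mol%), PhI(OAc)2 (1.1 equiv), CH2Cl2, rt; washed, dried, used as CH2Cl2 solution
Reagents that add atoms: none
Why: TEMPO-catalysed alcohol oxidation (oxoammonium cycle) stops cleanly at the aldehyde under near-neutral conditions, so the α-stereocentre is not epimerised.

Step 2
Reactants: 2 (R)-2-methylbutanal
Product: 3 (1E,3R)-1-iodo-3-methylpent-1-ene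
Conditions: CrCl2 (6 equiv), CHI3 (2 equiv), THF–dioxane, 0 °C → rt
Reagents that add atoms: iodoform, IC(I)I
Why: Takai olefination, in which the geminal dichromium carbenoid adds to the aldehyde and eliminates to the E-iodoalkene while the non-basic conditions leave the stereocentre untouched.

Step 3
Reactants: 3 (1E,3R)-1-iodo-3-methylpent-1-ene; 4 (2E)-penta-2,4-dienoic acid
Product: 5 (2E,4E,6E,8R)-8-methyldeca-2,4,6-trienoic acid
Conditions: Pd(OAc)2 (5 mol%), K2CO3 (2.5 equiv), Bu4NCl (1 equiv), DMF, 40 °C; then 1 M HCl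
Reagents that add atoms: none
Why: Heck reaction under phase-transfer (Jeffery) conditions, where the alkenylpalladium inserts the terminal CH2 of the dienoate and syn β-hydride elimination gives the all-E triene with retention of the iodoalkene geometry.

Step 4
Reactants: 5 (2E,4E,6E,8R)-8-methyldeca-2,4,6-trienoic acid; 6 3-aminophenol
Product: 8 (2E,4E,6E,8R)-N-(3-hydroxyphenyl)-8-methyldeca-2,4,6-trienamide, via trienoyl chloride 7 (not isolated)
Conditions: (COCl)2, DMF (cat.), CH2Cl2, 0 °C → rt; evaporate; then 6, pyridine, THF, 0 °C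
Reagents that add atoms: oxalyl chloride, ClC(=O)C(=O)Cl (its chlorine is held only in 7)
Why: Acid chloride formation followed by N-acylation (Schotten–Baumann type), selective because the aniline nitrogen is far more nucleophilic than the phenol oxygen.

Step 5
Reactants: 8 (2E,4E,6E,8R)-N-(3-hydroxyphenyl)-8-methyldeca-2,4,6-trienamide
Product: 10 (2E,4E,6E,8R)-N-(6,6-dimethoxy-3-oxocyclohexa-1,4-dien-1-yl)-8-methyldeca-2,4,6-trienamide, via para-methoxyphenol 9 (not isolated)
Conditions: PhI(OAc)2 (2.2 equiv), MeOH, 0 °C → rt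
Reagents that add atoms: methanol, CO
Why: Hypervalent-iodine oxidative dearomatisation, in which two successive two-electron phenol oxidations in methanol deliver both methoxy groups para to the hydroxyl (ortho to the amide) and give the quinone monoketal.

Step 6
Reactants: 10 (2E,4E,6E,8R)-N-(6,6-dimethoxy-3-oxocyclohexa-1,4-dien-1-yl)-8-methyldeca-2,4,6-trienamide
Product: 11 (2E,4E,6E,8R)-N-[(1S,6R)-2,2-dimethoxy-5-oxo-7-oxabicyclo[4.1.0]hept-3-en-3-yl]-8-methyldeca-2,4,6-trienamide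
Conditions: t-BuOOH (70% aq.), NaOH (aq.), N-benzylcinchoninium chloride (10 mol%), toluene, 0 °C → rt
Reagents that add atoms: tert-butyl hydroperoxide, CC(C)(C)OO
Why: Weitz–Scheffer nucleophilic epoxidation under chiral phase-transfer catalysis (Wynberg type), in which the hydroperoxide anion adds within the chiral ion pair to the more electrophilic unsubstituted enone alkene and sets both oxirane stereocentres (cis by ring constraint), the minor diastereomer being removed by recrystallisation.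

Step 7
Reactants: 11 (2E,4E,6E,8R)-N-[(1S,6R)-2,2-dimethoxy-5-oxo-7-oxabicyclo[4.1.0]hept-3-en-3-yl]-8-methyldeca-2,4,6-trienamide; 12 ethynylmagnesium bromide
Product: 13 (2E,4E,6E,8R)-N-[(1S,5R,6R)-5-ethynyl-5-hydroxy-2,2-dimethoxy-7-oxabicyclo[4.1.0]hept-3-en-3-yl]-8-methyldeca-2,4,6-trienamide (hydroxyl cis to the oxirane oxygen)
Conditions: 12 (4 equiv), CeCl3 (4 equiv), THF, −78 → −40 °C; NH4Cl (aq.)
Reagents that add atoms: none
Why: Organocerium 1,2-addition to the ketone, in which the first equivalent deprotonates the amide N–H and the nucleophile then attacks from the face opposite the oxirane oxygen, setting the tertiary carbinol with hydroxyl and epoxide cis.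

Step 8
Reactants: 13 (2E,4E,6E,8R)-N-[(1S,5R,6R)-5-ethynyl-5-hydroxy-2,2-dimethoxy-7-oxabicyclo[4.1.0]hept-3-en-3-yl]-8-methyldeca-2,4,6-trienamide
Product: 15 (2E,4E,6E,8R)-N-[(1S,5R,6R)-5-hydroxy-5-[(E)-2-iodoethenyl]-2,2-dimethoxy-7-oxabicyclo[4.1.0]hept-3-en-3-yl]-8-methyldeca-2,4,6-trienamide, via alkenylstannane 14 (not isolated)
Conditions: Bu3SnH (1.3 equiv), PdCl2(PPh3)2 (3 mol%), THF, 0 °C; then I2 (1.1 equiv), CH2Cl2, 0 °C
Reagents that add atoms: tributyltin hydride, CCCC[SnH](CCCC)CCCC (tin is held only in 14); iodine, II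
Why: Palladium-catalysed syn hydrostannation places tin on the distal carbon of the hindered tertiary propargylic alcohol, and iododestannylation with retention gives the E-iodoalkene.

Step 9
Reactants: 4 (2E)-penta-2,4-dienoic acid; 16 cyclopentane-1,3-dione
Product: 18 3-hydroxy-2-[(2E)-penta-2,4-dienoyl]cyclopent-2-en-1-one, via enol ester 17 (not isolated)
Conditions: DCC (1.1 equiv), 4-(dimethylamino)pyridine (DMAP, 1.2 equiv), CH2Cl2, 0 °C → rt; 1 M HCl wash
Reagents that add atoms: none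
Why: Steglich-type O-acylation of the dione followed by DMAP-mediated O-to-C acyl transfer to the thermodynamically favoured, hydrogen-bonded β-triketone.

Step 10
Reactants: 18 3-hydroxy-2-[(2E)-penta-2,4-dienoyl]cyclopent-2-en-1-one
Product: 20 (2E)-N-(2-hydroxy-5-oxocyclopent-1-en-1-yl)penta-2,4-dienamide, via oxime mesitylenesulfonate 19 (not isolated)
Conditions: MesSO2ONH2 (1.3 equiv), CH2Cl2, 0 °C → rt; then 2,6-lutidine, MeCN–H2O (9:1), rt
Reagents that add atoms: O-(mesitylsulfonyl)hydroxylamine, Cc1cc(C)c(S(=O)(=O)ON)c(C)c1 (nitrogen stays, the sulfonate is held only in 19); water, O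
Why: Proposed new method: the exocyclic carbonyl of the enolised β-triketone condenses with H2N–OSO2Mes to the oxime sulfonate 19, in which the enol O–H···N hydrogen bond holds the N–O bond anti to the ring carbon, so ionisation triggers a Beckmann 1,2-shift of the electron-rich ring carbon from carbon to nitrogen and water captures the N-alkenyl nitrilium ion to give the enol amide, forming the ring C–N bond without handling 2-aminocyclopentane-1,3-dione; the closest known reaction type is the Beckmann rearrangement of ketoxime O-sulfonates (alkenyl migration to enamides) and the Beckmann-type breakdown known for 2-(1-alkoxyiminoalkyl)cyclohexane-1,3-diones, not yet used preparatively on a 2-dienoyl cyclopentane-1,3-dione.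

Step 11
Reactants: 15 (2E,4E,6E,8R)-N-[(1S,5R,6R)-5-hydroxy-5-[(E)-2-iodoethenyl]-2,2-dimethoxy-7-oxabicyclo[4.1.0]hept-3-en-3-yl]-8-methyldeca-2,4,6-trienamide; 20 (2E)-N-(2-hydroxy-5-oxocyclopent-1-en-1-yl)penta-2,4-dienamide
Product: 21 (2E,4E,6E,8R)-N-[(1S,5S,6R)-5-hydroxy-5-{(1E,3E,5E)-7-[(2-hydroxy-5-oxocyclopent-1-en-1-yl)amino]-7-oxohepta-1,3,5-trien-1-yl}-2,2-dimethoxy-7-oxabicyclo[4.1.0]hept-3-en-3-yl]-8-methyldeca-2,4,6-trienamide
Conditions: Pd(OAc)2 (10 mol%), Bu4NCl (1 equiv), NaHCO3 (3 equiv), DMF, 40 °C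
Reagents that add atoms: none
Why: Heck reaction of an alkenyl iodide with an electron-poor terminal diene, in which insertion at the terminal CH2 and syn β-hydride elimination give the new E-alkene while both partner geometries are retained and no stereocentre is touched.

Step 12
Reactants: 21 (2E,4E,6E,8R)-N-[(1S,5S,6R)-5-hydroxy-5-{(1E,3E,5E)-7-[(2-hydroxy-5-oxocyclopent-1-en-1-yl)amino]-7-oxohepta-1,3,5-trien-1-yl}-2,2-dimethoxy-7-oxabicyclo[4.1.0]hept-3-en-3-yl]-8-methyldeca-2,4,6-trienamide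
Product: 22 (2E,4E,6E,8R)-N-[(1S,5S,6R)-5-hydroxy-5-{(1E,3E,5E)-7-[(2-hydroxy-5-oxocyclopent-1-en-1-yl)amino]-7-oxohepta-1,3,5-trien-1-yl}-2-oxo-7-oxabicyclo[4.1.0]hept-3-en-3-yl]-8-methyldeca-2,4,6-trienamide (CNP0596887.4)
Conditions: SiO2, 10% aq. oxalic acid, CH2Cl2, rt
Reagents that add atoms: water, O
Why: Mild acid-catalysed ketal hydrolysis on wet silica unmasks the enone carbonyl, the electron-poor trienamide chains disfavouring ionisation of the tertiary allylic alcohol so that the epoxide and carbinol stereocentres are untouched.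

**Compound list**
1 | (R)-2-methylbutan-1-ol | CC[C@@H](C)CO | starting material
2 | (R)-2-methylbutanal | CC[C@@H](C)C=O | intermediate
3 | (1E,3R)-1-iodo-3-methylpent-1-ene | CC[C@@H](C)/C=C/I | intermediate
4 | (2E)-penta-2,4-dienoic acid | C=C/C=C/C(=O)O | starting material
5 | (2E,4E,6E,8R)-8-methyldeca-2,4,6-trienoic acid | CC[C@@H](C)/C=C/C=C/C=C/C(=O)O | intermediate
6 | 3-aminophenol | Nc1cccc(O)c1 | starting material
7 | (2E,4E,6E,8R)-8-methyldeca-2,4,6-trienoyl chloride | CC[C@@H](C)/C=C/C=C/C=C/C(=O)Cl | intermediate (not isolated)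
8 | (2E,4E,6E,8R)-N-(3-hydroxyphenyl)-8-methyldeca-2,4,6-trienamide | CC[C@@H](C)/C=C/C=C/C=C/C(=O)Nc1cccc(O)c1 | intermediate
9 | (2E,4E,6E,8R)-N-(5-hydroxy-2-methoxyphenyl)-8-methyldeca-2,4,6-trienamide | CC[C@@H](C)/C=C/C=C/C=C/C(=O)Nc1cc(O)ccc1OC | intermediate (not isolated)
10 | (2E,4E,6E,8R)-N-(6,6-dimethoxy-3-oxocyclohexa-1,4-dien-1-yl)-8-methyldeca-2,4,6-trienamide | CC[C@@H](C)/C=C/C=C/C=C/C(=O)NC1=CC(=O)C=CC1(OC)OC | intermediate
11 | (2E,4E,6E,8R)-N-[(1S,6R)-2,2-dimethoxy-5-oxo-7-oxabicyclo[4.1.0]hept-3-en-3-yl]-8-methyldeca-2,4,6-trienamide | CC[C@@H](C)/C=C/C=C/C=C/C(=O)NC1=CC(=O)[C@@H]2O[C@@H]2C1(OC)OC | intermediate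
12 | ethynylmagnesium bromide | C#C[Mg]Br | starting material
13 | (2E,4E,6E,8R)-N-[(1S,5R,6R)-5-ethynyl-5-hydroxy-2,2-dimethoxy-7-oxabicyclo[4.1.0]hept-3-en-3-yl]-8-methyldeca-2,4,6-trienamide | CC[C@@H](C)/C=C/C=C/C=C/C(=O)NC1=C[C@@](O)(C#C)[C@@H]2O[C@@H]2C1(OC)OC | intermediate
14 | (2E,4E,6E,8R)-N-[(1S,5R,6R)-5-hydroxy-2,2-dimethoxy-5-[(E)-2-(tributylstannyl)ethenyl]-7-oxabicyclo[4.1.0]hept-3-en-3-yl]-8-methyldeca-2,4,6-trienamide | CC[C@@H](C)/C=C/C=C/C=C/C(=O)NC1=C[C@@](O)(/C=C/[Sn](CCCC)(CCCC)CCCC)[C@@H]2O[C@@H]2C1(OC)OC | intermediate (not isolated)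
15 | (2E,4E,6E,8R)-N-[(1S,5R,6R)-5-hydroxy-5-[(E)-2-iodoethenyl]-2,2-dimethoxy-7-oxabicyclo[4.1.0]hept-3-en-3-yl]-8-methyldeca-2,4,6-trienamide | CC[C@@H](C)/C=C/C=C/C=C/C(=O)NC1=C[C@@](O)(/C=C/I)[C@@H]2O[C@@H]2C1(OC)OC | intermediate
16 | cyclopentane-1,3-dione | O=C1CCC(=O)C1 | starting material
17 | 3-oxocyclopent-1-en-1-yl (2E)-penta-2,4-dienoate | C=C/C=C/C(=O)OC1=CC(=O)CC1 | intermediate (not isolated)
18 | 3-hydroxy-2-[(2E)-penta-2,4-dienoyl]cyclopent-2-en-1-one | C=C/C=C/C(=O)C1=C(O)CCC1=O | intermediate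
19 | 3-hydroxy-2-[(1E,2E)-1-{[(2,4,6-trimethylphenyl)sulfonyl]oxyimino}penta-2,4-dien-1-yl]cyclopent-2-en-1-one (N–O anti to the ring) | Cc1cc(C)c(c(C)c1)S(=O)(=O)O/N=C(/C2=C(O)CCC2=O)\C=C\C=C | intermediate (not isolated)
20 | (2E)-N-(2-hydroxy-5-oxocyclopent-1-en-1-yl)penta-2,4-dienamide | C=C/C=C/C(=O)NC1=C(O)CCC1=O | intermediate
21 | (2E,4E,6E,8R)-N-[(1S,5S,6R)-5-hydroxy-5-{(1E,3E,5E)-7-[(2-hydroxy-5-oxocyclopent-1-en-1-yl)amino]-7-oxohepta-1,3,5-trien-1-yl}-2,2-dimethoxy-7-oxabicyclo[4.1.0]hept-3-en-3-yl]-8-methyldeca-2,4,6-trienamide | CC[C@@H](C)/C=C/C=C/C=C/C(=O)NC1=C[C@@](O)(/C=C/C=C/C=C/C(=O)NC3=C(O)CCC3=O)[C@@H]2O[C@@H]2C1(OC)OC | intermediate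
22 | (2E,4E,6E,8R)-N-[(1S,5S,6R)-5-hydroxy-5-{(1E,3E,5E)-7-[(2-hydroxy-5-oxocyclopent-1-en-1-yl)amino]-7-oxohepta-1,3,5-trien-1-yl}-2-oxo-7-oxabicyclo[4.1.0]hept-3-en-3-yl]-8-methyldeca-2,4,6-trienamide | CC[C@@H](C)/C=C/C=C/C=C/C(=O)NC1=C[C@@](O)(/C=C/C=C/C=C/C(=O)NC2=C(O)CCC2=O)[C@@H]2O[C@@H]2C1=O | target

**Step count**
Total: 12 steps. Longest linear sequence: 10 steps (steps 1–8, 11, 12).

**Three steps most likely to fail**

Step 10 (the new Beckmann-type shift). Risks: the nitrilium ion may be captured by the neighbouring enol oxygen to give a fused oxazole; the aminating reagent may add in conjugate fashion to the dienone; the dienyl group may migrate if the oxime does not adopt the hydrogen-bonded geometry. Fallback with known chemistry, setting out from cyclopentane-1,3-dione 16 and acid 4: nitrosation of 16 (NaNO2, aq. HCl, 0 °C) gives 2-(hydroxyimino)cyclopentane-1,3-dione F1. Hydrogenation (H2, Pd/C, HCl, MeOH) gives 2-amino-3-hydroxycyclopent-2-en-1-one hydrochloride F2. Acid 4 is converted with oxalyl chloride into (2E)-penta-2,4-dienoyl chloride F3, which acylates F2 (Et3N, THF, 0 °C) to give 20, where the route is rejoined.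

Step 6 (asymmetric epoxidation). Risk: facial selectivity of this catalyst class is good but not complete, and the two epoxide diastereomers differ only far from the side-chain stereocentre, so they may not separate. Fallback, setting out from 3-aminophenol 6: Boc2O (THF, rt) gives tert-butyl (3-hydroxyphenyl)carbamate F4. PhI(OAc)2 in MeOH gives tert-butyl (6,6-dimethoxy-3-oxocyclohexa-1,4-dien-1-yl)carbamate F5. The same phase-transfer epoxidation gives crystalline tert-butyl [(1S,6R)-2,2-dimethoxy-5-oxo-7-oxabicyclo[4.1.0]hept-3-en-3-yl]carbamate F6, which as a pair of enantiomers is brought to >99% ee by recrystallisation. Deprotonation (LiHMDS, THF, −78 °C) and acylation with trienoyl chloride 7 gives tert-butyl N-[(1S,6R)-2,2-dimethoxy-5-oxo-7-oxabicyclo[4.1.0]hept-3-en-3-yl]-N-[(2E,4E,6E,8R)-8-methyldeca-2,4,6-trienoyl]carbamate F7. Mg(ClO4)2 in MeCN removes the Boc group selectively and the route is rejoined at 11.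

Step 11 (late Heck coupling). Risk: the acidic, chelating enol amide of 20 may bind palladium or decompose under the basic conditions, and the polyene product is sensitive. Fallback, setting out from iodoalkene 15: Heck coupling with plain acid 4 (Pd(OAc)2, K2CO3, Bu4NCl, DMF, as in step 3) gives (2E,4E,6E)-7-[(1R,2S,6S)-2-hydroxy-5,5-dimethoxy-4-{[(2E,4E,6E,8R)-8-methyldeca-2,4,6-trienoyl]amino}-7-oxabicyclo[4.1.0]hept-3-en-2-yl]hepta-2,4,6-trienoic acid F8. Amide formation with the aminocyclopentenolone salt F2 (made as in the fallback to step 10; EDC·HCl, HOBt, Et3N, DMF, 0 °C) then attaches the five-membered ring last and rejoins the route at 21.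

Further compounds
F1 | step 10 | 2-(hydroxyimino)cyclopentane-1,3-dione | ON=C1C(=O)CCC1=O
F2 | step 10 | 2-amino-3-hydroxycyclopent-2-en-1-one hydrochloride | Cl.NC1=C(O)CCC1=O
F3 | step 10 | (2E)-penta-2,4-dienoyl chloride | C=C/C=C/C(=O)Cl
F4 | step 6 | tert-butyl (3-hydroxyphenyl)carbamate | CC(C)(C)OC(=O)Nc1cccc(O)c1
F5 | step 6 | tert-butyl (6,6-dimethoxy-3-oxocyclohexa-1,4-dien-1-yl)carbamate | CC(C)(C)OC(=O)NC1=CC(=O)C=CC1(OC)OC
F6 | step 6 | tert-butyl [(1S,6R)-2,2-dimethoxy-5-oxo-7-oxabicyclo[4.1.0]hept-3-en-3-yl]carbamate | CC(C)(C)OC(=O)NC1=CC(=O)[C@@H]2O[C@@H]2C1(OC)OC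
F7 | step 6 | tert-butyl N-[(1S,6R)-2,2-dimethoxy-5-oxo-7-oxabicyclo[4.1.0]hept-3-en-3-yl]-N-[(2E,4E,6E,8R)-8-methyldeca-2,4,6-trienoyl]carbamate | CC[C@@H](C)/C=C/C=C/C=C/C(=O)N(C(=O)OC(C)(C)C)C1=CC(=O)[C@@H]2O[C@@H]2C1(OC)OC
F8 | step 11 | (2E,4E,6E)-7-[(1R,2S,6S)-2-hydroxy-5,5-dimethoxy-4-{[(2E,4E,6E,8R)-8-methyldeca-2,4,6-trienoyl]amino}-7-oxabicyclo[4.1.0]hept-3-en-2-yl]hepta-2,4,6-trienoic acid | CC[C@@H](C)/C=C/C=C/C=C/C(=O)NC1=C[C@@](O)(/C=C/C=C/C=C/C(=O)O)[C@@H]2O[C@@H]2C1(OC)OC
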